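**Strategy.** Everything rests on cutting ring C at C4–C4a and O1–C2. Ring A (C4a–C8a) with its 5-methoxy, 7-hydroxy and 8-formyl groups is 2,6-dihydroxy-4-methoxybenzaldehyde substituted at one ring carbon and the adjacent oxygen. That aldehyde has a twofold axis, so its two free ring carbons and its two hydroxyls are equivalent and no C6/C8 choice exists. In one operation a chiral phosphoric acid joins it to a 2-arylacrolein that carries the prenylated, bis-MOM-protected ring B. Friedel–Crafts conjugate addition forms C4–C4a, enantioselective protonation sets C3 as R, and lactol closure forms O1–C2. Lactol reduction, Mitsunobu reclosure and MOM removal complete the isoflavan.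

Key step: step 7

Remarks on the chemistry:
- The sense of induction of a new protonation cannot be predicted. The catalyst enantiomer that leads to the 3R series would be fixed in a first trial.
- Lactol 15 is freed from catalyst and surplus 2 by a cold filtration through a short silica pad and reduced the same day without chromatography, because C3 is the α-carbon of a masked aldehyde.
- Ring B carries MOM ethers by design: they direct both lithiations, tolerate the acid catalyst, and keep the 2'-oxygen from closing a five-membered ether in step 9. Compound 2 is used unprotected so that its symmetry stays intact.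

Step 1
Reactants: 1 2,4,6-trihydroxybenzaldehyde
Product: 2 2,6-dihydroxy-4-methoxybenzaldehyde
Conditions: MeI (1.0 equiv), K2CO3 (1.0 equiv), acetone, 0 °C to rt
Reagents that add atoms: iodomethane, CI
Why: Williamson ether synthesis under base-limited conditions: the 4-hydroxyl, para to the formyl group and not chelated to it, is the most acidic and should be alkylated first, and limiting base and electrophile should hold the reaction at the symmetric mono-ether.

Step 2
Reactants: 3 resorcinol
Product: 4 1,3-bis(methoxymethoxy)benzene
Conditions: NaH (2.4 equiv), DMF, 0 °C; MOMCl (2.4 equiv), 0 °C to rt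
Reagents that add atoms: chloromethyl methyl ether, COCCl
Why: Williamson-type O-alkylation of the bis-phenoxide with the reactive α-chloro ether should give the bis-acetal (MOM protection).

Step 3
Reactants: 4 1,3-bis(methoxymethoxy)benzene; 5 prenyl bromide (1-bromo-3-methylbut-2-ene)
Product: 7 1,3-bis(methoxymethoxy)-2-(3-methylbut-2-en-1-yl)benzene, via aryllithium 6 (not isolated)
Conditions: n-BuLi (1.1 equiv), THF, 0 °C to rt; CuI (10 mol%), then 5, −78 °C to rt
Reagents that add atoms: none
Why: Directed ortho-metalation removes the C2 hydrogen flanked by both MOM ethers, and copper-catalysed SN2 alkylation of the aryllithium at the primary carbon of the allylic bromide should give the linear prenyl arene.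

Step 4
Reactants: 7 1,3-bis(methoxymethoxy)-2-(3-methylbut-2-en-1-yl)benzene
Product: 9 2-[2,4-bis(methoxymethoxy)-3-(3-methylbut-2-en-1-yl)phenyl]-4,4,5,5-tetramethyl-1,3,2-dioxaborolane, via aryllithium 8 (not isolated)
Conditions: n-BuLi (1.2 equiv), TMEDA (1.2 equiv), THF, −20 to 0 °C; then 2-isopropoxy-4,4,5,5-tetramethyl-1,3,2-dioxaborolane, −78 °C to rt; aqueous work-up
Reagents that add atoms: 2-isopropoxy-4,4,5,5-tetramethyl-1,3,2-dioxaborolane, CC(C)OB1OC(C)(C)C(C)(C)O1
Why: A second directed ortho-metalation next to a MOM ether (C4 and C6 are equivalent), expected to outrun deprotonation of the hindered prenyl methylene, followed by trapping of the aryllithium with the isopropoxyboronate should give the pinacol boronate (lithiation–borylation).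

Step 5
Reactants: 9 2-[2,4-bis(methoxymethoxy)-3-(3-methylbut-2-en-1-yl)phenyl]-4,4,5,5-tetramethyl-1,3,2-dioxaborolane; 10 2-bromoprop-2-en-1-ol
Product: 11 2-[2,4-bis(methoxymethoxy)-3-(3-methylbut-2-en-1-yl)phenyl]prop-2-en-1-ol
Conditions: Pd(PPh3)4 (5 mol%), K2CO3 (3 equiv), 1,4-dioxane/H2O 4:1, 80 °C
Reagents that add atoms: none
Why: Suzuki–Miyaura coupling of the aryl boronate with the vinyl bromide under zerovalent palladium catalysis joins C1' to the future C3; the free hydroxyl, the acetals and the prenyl alkene are inert to these conditions.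

Step 6
Reactants: 11 2-[2,4-bis(methoxymethoxy)-3-(3-methylbut-2-en-1-yl)phenyl]prop-2-en-1-ol
Product: 12 2-[2,4-bis(methoxymethoxy)-3-(3-methylbut-2-en-1-yl)phenyl]prop-2-enal
Conditions: activated MnO2 (15 equiv), CH2Cl2, rt; used at once
Reagents that add atoms: none
Why: Allylic alcohol oxidation with MnO2 is selective for the allylic position and stops at the enal, leaving the isolated prenyl alkene and the acetals untouched; the 2-arylacrolein is taken on directly because such enals dimerise on storage.

Step 7
Reactants: 2 2,6-dihydroxy-4-methoxybenzaldehyde; 12 2-[2,4-bis(methoxymethoxy)-3-(3-methylbut-2-en-1-yl)phenyl]prop-2-enal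
Product: 15 (3R)-3-[2,4-bis(methoxymethoxy)-3-(3-methylbut-2-en-1-yl)phenyl]-2,7-dihydroxy-5-methoxy-3,4-dihydro-2H-chromene-8-carbaldehyde (lactol; both C2 anomers), via enol 13 (not isolated), via open-chain aldehyde 14 (not isolated)
Conditions: 3,3'-bis(2,4,6-triisopropylphenyl)-1,1'-binaphthyl-2,2'-diyl hydrogen phosphate (10 mol%, the enantiomer that gives the 3R lactol), 2 (2.5 equiv), 12 added over 6 h, CH2Cl2, 4 Å MS, −20 °C
Reagents that add atoms: none
Why: Proposed new method: the phosphoric acid should bind the enal carbonyl of 12 through its P–OH and a phenolic O–H of 2 through its P=O, so that the free ring carbon of 2 (ortho and para to oxygen) attacks the unsubstituted methylene (C4–C4a), the catalyst-bound enol 13 is protonated at C3, and the neighbouring hydroxyl adds to the aldehyde of 14 (O1–C2). The closest known reaction types are the Friedel–Crafts conjugate addition of indoles to α-substituted acroleins with catalytic enantioselective protonation and the annulation of phenols with enals to chroman-2-ols; a phenol nucleophile combined with enantioselective α-protonation has not been shown. Ring C closes by 6-exo-trig hemiacetalisation of the C8a hydroxyl onto C2. C3 is controlled by the chiral phosphate, which delivers the proton to one face of the hydrogen-bonded enol, whereas C2 forms as both anomers and loses its stereogenicity in step 8. The step needs carbon- rather than oxygen-alkylation, 1,4- rather than 1,2-addition, mono-alkylation and survival of the enolisable α-aryl aldehyde: the twofold symmetry of 2 makes both ring carbons and both hydroxyls equivalent so that no regiochemical question arises, the excess of 2 and the slow addition of 12 hold back double alkylation and enal self-condensation, and lactol closure masks the aldehyde.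

Step 8
Reactants: 15 (3R)-3-[2,4-bis(methoxymethoxy)-3-(3-methylbut-2-en-1-yl)phenyl]-2,7-dihydroxy-5-methoxy-3,4-dihydro-2H-chromene-8-carbaldehyde
Product: 16 3-{(2R)-2-[2,4-bis(methoxymethoxy)-3-(3-methylbut-2-en-1-yl)phenyl]-3-hydroxypropyl}-2,6-dihydroxy-4-methoxybenzaldehyde
Conditions: NaBH(OAc)3 (2.5 equiv), THF, 0 °C to rt
Reagents that add atoms: none
Why: Chemoselective hydride reduction: lactol 15 stands in ring–chain equilibrium with its hydroxy-aldehyde form (the species listed as 14), whose aliphatic aldehyde takes up hydride, while the C8 aldehyde, a strongly hydrogen-bonded vinylogous ester flanked by two oxygen substituents, should be a poor acceptor for the mild acetoxyborohydride, and the non-basic medium should leave C3 untouched.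

Step 9
Reactants: 16 3-{(2R)-2-[2,4-bis(methoxymethoxy)-3-(3-methylbut-2-en-1-yl)phenyl]-3-hydroxypropyl}-2,6-dihydroxy-4-methoxybenzaldehyde
Product: 17 (3R)-3-[2,4-bis(methoxymethoxy)-3-(3-methylbut-2-en-1-yl)phenyl]-7-hydroxy-5-methoxy-3,4-dihydro-2H-chromene-8-carbaldehyde
Conditions: PPh3 (1.5 equiv), DIAD (1.5 equiv), THF (0.02 M), 0 °C to rt
Reagents that add atoms: none
Why: Intramolecular Mitsunobu etherification: only the C8a hydroxyl can reach the activated primary carbon (6-exo-tet), the C7 hydroxyl cannot close a ring of sensible size and ring B is protected, and because displacement occurs at C2 the C3 centre is not involved.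

Step 10
Reactants: 17 (3R)-3-[2,4-bis(methoxymethoxy)-3-(3-methylbut-2-en-1-yl)phenyl]-7-hydroxy-5-methoxy-3,4-dihydro-2H-chromene-8-carbaldehyde
Product: 18 (3R)-3-[2,4-dihydroxy-3-(3-methylbut-2-en-1-yl)phenyl]-7-hydroxy-5-methoxy-3,4-dihydro-2H-chromene-8-carbaldehyde
Conditions: HCl (1 M in MeOH), 25 to 40 °C; then aq. NaHCO3
Reagents that add atoms: none
Why: Acid-catalysed acetal exchange of the two aryl MOM ethers in methanol (the formaldehyde unit leaves as dimethoxymethane), under mild conditions of the kind used for prenylated polyphenols and kept short so that the prenyl group does not cyclise onto the flanking phenols.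

**Compound list**

1 | 2,4,6-trihydroxybenzaldehyde | O=Cc1c(O)cc(O)cc1O | starting material
2 | 2,6-dihydroxy-4-methoxybenzaldehyde | COc1cc(O)c(C=O)c(O)c1 | intermediate
3 | resorcinol (benzene-1,3-diol) | Oc1cccc(O)c1 | starting material
4 | 1,3-bis(methoxymethoxy)benzene | COCOc1cccc(OCOC)c1 | intermediate
5 | prenyl bromide (1-bromo-3-methylbut-2-ene) | CC(C)=CCBr | starting material
6 | [2,6-bis(methoxymethoxy)phenyl]lithium (formed in the flask) | [Li]c1c(OCOC)cccc1OCOC | intermediate
7 | 1,3-bis(methoxymethoxy)-2-(3-methylbut-2-en-1-yl)benzene | COCOc1cccc(OCOC)c1CC=C(C)C | intermediate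
8 | [2,4-bis(methoxymethoxy)-3-(3-methylbut-2-en-1-yl)phenyl]lithium (formed in the flask) | [Li]c1ccc(OCOC)c(CC=C(C)C)c1OCOC | intermediate
9 | 2-[2,4-bis(methoxymethoxy)-3-(3-methylbut-2-en-1-yl)phenyl]-4,4,5,5-tetramethyl-1,3,2-dioxaborolane | CC1(C)OB(OC1(C)C)c1ccc(OCOC)c(CC=C(C)C)c1OCOC | intermediate
10 | 2-bromoprop-2-en-1-ol | C=C(Br)CO | starting material
11 | 2-[2,4-bis(methoxymethoxy)-3-(3-methylbut-2-en-1-yl)phenyl]prop-2-en-1-ol | C=C(CO)c1ccc(OCOC)c(CC=C(C)C)c1OCOC | intermediate
12 | 2-[2,4-bis(methoxymethoxy)-3-(3-methylbut-2-en-1-yl)phenyl]prop-2-enal (key-step precursor) | C=C(C=O)c1ccc(OCOC)c(CC=C(C)C)c1OCOC | intermediate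
13 | 3-{2-[2,4-bis(methoxymethoxy)-3-(3-methylbut-2-en-1-yl)phenyl]-3-hydroxyprop-2-en-1-yl}-2,6-dihydroxy-4-methoxybenzaldehyde (enol, either geometry; formed in the flask) | COc1cc(O)c(C=O)c(O)c1CC(=CO)c1ccc(OCOC)c(CC=C(C)C)c1OCOC | intermediate
14 | (2R)-2-[2,4-bis(methoxymethoxy)-3-(3-methylbut-2-en-1-yl)phenyl]-3-(3-formyl-2,4-dihydroxy-6-methoxyphenyl)propanal (formed in the flask) | COc1cc(O)c(C=O)c(O)c1C[C@H](c1ccc(OCOC)c(CC=C(C)C)c1OCOC)C=O | intermediate
15 | (3R)-3-[2,4-bis(methoxymethoxy)-3-(3-methylbut-2-en-1-yl)phenyl]-2,7-dihydroxy-5-methoxy-3,4-dihydro-2H-chromene-8-carbaldehyde (8-formyl-7-hydroxy-5-methoxyisoflavan-2-ol, ring B bis-MOM ether; both C2 anomers; key-step product) | COc1cc(O)c(C=O)c2c1C[C@H](c1ccc(OCOC)c(CC=C(C)C)c1OCOC)C(O)O2 | intermediate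
16 | 3-{(2R)-2-[2,4-bis(methoxymethoxy)-3-(3-methylbut-2-en-1-yl)phenyl]-3-hydroxypropyl}-2,6-dihydroxy-4-methoxybenzaldehyde | COc1cc(O)c(C=O)c(O)c1C[C@H](c1ccc(OCOC)c(CC=C(C)C)c1OCOC)CO | intermediate
17 | (3R)-3-[2,4-bis(methoxymethoxy)-3-(3-methylbut-2-en-1-yl)phenyl]-7-hydroxy-5-methoxy-3,4-dihydro-2H-chromene-8-carbaldehyde | COc1cc(O)c(C=O)c2c1C[C@H](c1ccc(OCOC)c(CC=C(C)C)c1OCOC)CO2 | intermediate
18 | (3R)-3-[2,4-dihydroxy-3-(3-methylbut-2-en-1-yl)phenyl]-7-hydroxy-5-methoxy-3,4-dihydro-2H-chromene-8-carbaldehyde | COc1cc(O)c(C=O)c2c1C[C@H](c1ccc(O)c(CC=C(C)C)c1O)CO2 | target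

**Totals**

Total step count: 10.
Longest linear sequence: 9 steps (steps 2 to 10, from resorcinol); step 1 is a one-step side branch.

**Steps most likely to fail**

1. Step 7. What may go wrong: oxygen- instead of carbon-alkylation, 1,2-addition at the enal carbonyl followed by dehydration, self-condensation of the 2-arylacrolein before it is intercepted, weak facial discrimination in the proton transfer, or erosion of C3 through enolisation or dehydration of the lactol. Fallback (known chemistry; sets out from 2 and 12, returns at 16): the union is run without asymmetric induction as a plain Brønsted-acid phenol–enal annulation of the type long used for chroman-2-ols (diphenyl phosphate, 10 mol%, CH2Cl2, 0 °C). This would give racemic 3-[2,4-bis(methoxymethoxy)-3-(3-methylbut-2-en-1-yl)phenyl]-2,7-dihydroxy-5-methoxy-3,4-dihydro-2H-chromene-8-carbaldehyde F1. Reduction with NaBH(OAc)3 as in step 8 would give racemic 3-{2-[2,4-bis(methoxymethoxy)-3-(3-methylbut-2-en-1-yl)phenyl]-3-hydroxypropyl}-2,6-dihydroxy-4-methoxybenzaldehyde F2. Lipase-catalysed kinetic resolution (Burkholderia cepacia lipase, vinyl acetate, tert-butyl methyl ether, 25 °C) then acetylates the primary hydroxyl of one enantiomer only, the phenols being left alone. The proposal assumes that the (S)-alcohol reacts faster, giving (2S)-2-[2,4-bis(methoxymethoxy)-3-(3-methylbut-2-en-1-yl)phenyl]-3-(3-formyl-2,4-dihydroxy-6-methoxyphenyl)propyl acetate F3 and leaving the (R)-diol 16, which re-enters at step 9. The enantiomer preference and the selectivity factor would have to be established on small scale, and conversion would be taken past the half-way point to secure the remaining alcohol. This fallback answers only loss of enantiocontrol; it still needs the same C4–C4a bond formation.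

2. Step 8. What may go wrong: hydride transfer to the C8 aldehyde as well (possibly delivered through a boron-bound phenol), or slow ring opening of the lactol that leaves time for enolisation at C3. Fallback (sets out from 15, returns at 16; no new compound, F0): the reduction is handed to an enzyme instead of a hydride reagent. An NADPH-dependent ketoreductase or alcohol dehydrogenase chosen from a commercial panel would be used with glucose/glucose dehydrogenase cofactor recycling in phosphate buffer (pH 7) with DMSO co-solvent at 30 °C. Enzymes of this class reduce 2-arylpropanal-type aldehydes and select by binding rather than by carbonyl electrophilicity, so the chelated, phenolate-like C8 aldehyde should not be accepted. Acceptance of this bulky substrate would have to be screened.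

3. Step 10. What may go wrong: acid-promoted cyclisation of the prenyl group onto the flanking 2'- or 4'-hydroxyl to a dimethylchroman, or addition of methanol or HCl across the prenyl alkene, before both acetals are cleaved. Fallback (sets out from 17, returns at 18): aprotic silyl-transfer cleavage in place of protic solvolysis. TMSOTf (6 equiv) and 2,2'-bipyridyl (9 equiv) in MeCN at 0 °C move the aryl oxygens from the acetal carbon to silicon, the methoxymethyl groups leaving as an N-(methoxymethyl)bipyridinium salt, so that no free Brønsted acid meets the prenyl group. The 7-hydroxyl is silylated as well, giving (3R)-5-methoxy-3-[3-(3-methylbut-2-en-1-yl)-2,4-bis(trimethylsilyloxy)phenyl]-7-(trimethylsilyloxy)-3,4-dihydro-2H-chromene-8-carbaldehyde F4. Stirring with water at rt then hydrolyses the three aryl silyl ethers to 18.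

**Further compounds**

F1 | step 7 | racemic 3-[2,4-bis(methoxymethoxy)-3-(3-methylbut-2-en-1-yl)phenyl]-2,7-dihydroxy-5-methoxy-3,4-dihydro-2H-chromene-8-carbaldehyde | COc1cc(O)c(C=O)c2c1CC(c1ccc(OCOC)c(CC=C(C)C)c1OCOC)C(O)O2
F2 | step 7 | racemic 3-{2-[2,4-bis(methoxymethoxy)-3-(3-methylbut-2-en-1-yl)phenyl]-3-hydroxypropyl}-2,6-dihydroxy-4-methoxybenzaldehyde | COc1cc(O)c(C=O)c(O)c1CC(c1ccc(OCOC)c(CC=C(C)C)c1OCOC)CO
F3 | step 7 | (2S)-2-[2,4-bis(methoxymethoxy)-3-(3-methylbut-2-en-1-yl)phenyl]-3-(3-formyl-2,4-dihydroxy-6-methoxyphenyl)propyl acetate | COc1cc(O)c(C=O)c(O)c1C[C@@H](c1ccc(OCOC)c(CC=C(C)C)c1OCOC)COC(C)=O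
F0 | step 8 | none | none
F4 | step 10 | (3R)-5-methoxy-3-[3-(3-methylbut-2-en-1-yl)-2,4-bis(trimethylsilyloxy)phenyl]-7-(trimethylsilyloxy)-3,4-dihydro-2H-chromene-8-carbaldehyde | COc1cc(O[Si](C)(C)C)c(C=O)c2c1C[C@H](c1ccc(O[Si](C)(C)C)c(CC=C(C)C)c1O[Si](C)(C)C)CO2
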